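**Plan**

1. Retrosynthesis: the butenolide is opened at the C14–C15 bond (with C13=C14) to the C13 ketone / C16 dimethyl acetal 21 and a one-carbon diazo reagent. In the lactone ring O–C16–C13=C14–C15, the oxygen-bound CH2 (C15) lies 1,5 to the vinylic CH (C14), so C15 can begin as an acetal O–CH3 group into which a C14 alkylidene carbene inserts.
2. Rings A and B are cut at C4–C5 and C9–C10 (with C8=C17) to an E,E-polyene β-keto ester. The chain is cut at C1–C2 and C11–C12 to geranyl bromide, 1,1-dimethoxyacetone and a 2-methylacetoacetate.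
3. Forward: C11–C12 alkylation, ketone masking, terminal allylic oxidation and bromination, dianion alkylation (C1–C2), then ring A and ring B in one oxidative radical bicyclisation. C3 is deoxygenated through a temporary 3,19-thionocarbonate ring, and the butenolide ring is closed last.
4. Stereochemistry: the absolute sense comes from an 8-phenylmenthyl ester in the first ring closure. C5, C9 and C10 follow from the E,E-olefins through a chair–chair array, and C4 from the axial preference of the ester.

Key step: step 15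

Assumption: the (1S,2R,5S)-8-phenylmenthyl ester is taken to steer the bicyclisation into the ent series (10α-methyl), the mirror image of the sense assumed for its antipode; if the sense proves opposite, the (1R,2S,5R)-auxiliary is used.
Assumption: the masked C13 carbinol centre (5 to 20), the α-carbon of the β-keto esters 11 and 13, and the acetal carbon C16 (25, 26) are carried as mixtures of both configurations, since each is erased later; their SMILES leave these centres undefined. Locants are those of the ent-labdane skeleton.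

**Route**

Step 1
Reactants: 1 1,1-dimethoxypropan-2-one; 2 geranyl bromide
Product: 4 (E)-1,1-dimethoxy-6,10-dimethylundeca-5,9-dien-2-one, via lithium enolate 3 (not isolated)
Conditions: LiN(i-Pr)2, THF, −78 °C; then 2, DMPU, −78 → 0 °C
Reagents that add atoms: none
Why: The kinetic lithium enolate of the methyl ketone is C-alkylated by the allylic bromide in an SN2 enolate alkylation, which forms C11–C12 and carries the E-olefin of the geranyl unit over unchanged.

Step 2
Reactants: 4 (E)-1,1-dimethoxy-6,10-dimethylundeca-5,9-dien-2-one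
Product: 5 (E)-1,1-dimethoxy-6,10-dimethylundeca-5,9-dien-2-ol
Conditions: NaBH4, MeOH, 0 °C
Reagents that add atoms: none
Why: Borohydride reduction masks the future C13 ketone as an alcohol so that it survives the dianion and LiAlH4 steps; the new carbinol centre is not controlled and is removed in step 14.

Step 3
Reactants: 5 (E)-1,1-dimethoxy-6,10-dimethylundeca-5,9-dien-2-ol
Product: 6 tert-butyldimethylsilyl ether of 5
Conditions: TBSCl, imidazole, DMF, rt
Reagents that add atoms: tert-butyldimethylsilyl chloride, CC(C)(C)[Si](C)(C)Cl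
Why: Standard silylation of a secondary alcohol gives an ether stable to base, hydride, tin radicals and weak acid.

Step 4
Reactants: 6 tert-butyldimethylsilyl ether of 5
Product: 7 (2E,6E)-10-(tert-butyldimethylsilyloxy)-11,11-dimethoxy-2,6-dimethylundeca-2,6-dien-1-ol
Conditions: SeO2 (cat.), t-BuOOH, salicylic acid (cat.), CH2Cl2, 0 °C → rt
Reagents that add atoms: tert-butyl hydroperoxide, CC(C)(C)OO
Why: SeO2-catalysed allylic oxidation (ene reaction, then [2,3]-sigmatropic shift) is selective for the E-methyl of the terminal trisubstituted olefin of polyprenyl chains and gives the E-allylic alcohol whose carbon becomes C1.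

Step 5
Reactants: 7 (2E,6E)-10-(tert-butyldimethylsilyloxy)-11,11-dimethoxy-2,6-dimethylundeca-2,6-dien-1-ol
Product: 8 (2E,6E)-1-bromo-10-(tert-butyldimethylsilyloxy)-11,11-dimethoxy-2,6-dimethylundeca-2,6-diene
Conditions: CBr4, PPh3, 2,6-lutidine, CH2Cl2, 0 °C
Reagents that add atoms: carbon tetrabromide, BrC(Br)(Br)Br
Why: The Appel reaction converts the primary allylic alcohol into the bromide under neutral conditions that leave the acetal, the silyl ether and the olefin geometry intact.

Step 6
Reactants: 9 ethyl 2-methyl-3-oxobutanoate; 10 (1S,2R,5S)-5-methyl-2-(2-phenylpropan-2-yl)cyclohexan-1-ol [(+)-8-phenylmenthol]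
Product: 11 (1S,2R,5S)-8-phenylmenthyl 2-methyl-3-oxobutanoate
Conditions: DMAP (cat.), toluene, reflux (−EtOH)
Reagents that add atoms: none
Why: DMAP-catalysed transesterification of a β-keto ester attaches the chiral auxiliary; the epimeric α-carbon later becomes the radical centre.

Step 7
Reactants: 11 (1S,2R,5S)-8-phenylmenthyl 2-methyl-3-oxobutanoate; 8 (2E,6E)-1-bromo-10-(tert-butyldimethylsilyloxy)-11,11-dimethoxy-2,6-dimethylundeca-2,6-diene
Product: 13 (1S,2R,5S)-8-phenylmenthyl (6E,10E)-14-(tert-butyldimethylsilyloxy)-15,15-dimethoxy-2,6,10-trimethyl-3-oxopentadeca-6,10-dienoate, via dilithium dianion 12 (not isolated)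
Conditions: LiN(i-Pr)2 (2.2 equiv), THF, 0 °C; then 8, −78 → 0 °C
Reagents that add atoms: none
Why: In this γ-alkylation of an acetoacetate dianion the more basic terminal carbanion displaces the allylic bromide (SN2), forming C1–C2 and completing the open-chain cyclisation precursor.

Step 8
Reactants: 13 (1S,2R,5S)-8-phenylmenthyl (6E,10E)-14-(tert-butyldimethylsilyloxy)-15,15-dimethoxy-2,6,10-trimethyl-3-oxopentadeca-6,10-dienoate
Product: 14 (1S,2R,5S)-8-phenylmenthyl 13-(tert-butyldimethylsilyloxy)-16,16-dimethoxy-3-oxo-14,15-dinor-ent-labd-8(17)-en-19-oate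
Conditions: Mn(OAc)3·2H2O (2.2 equiv), Cu(OAc)2·H2O (1 equiv), degassed AcOH, rt
Reagents that add atoms: none
Why: In this oxidative free-radical polyene cyclisation, trivalent manganese oxidises the β-keto ester enolate to the C4 radical, two 6-endo closures through a chair–chair array build ring A and then ring B as a trans-decalin (C5, C9 and C10 from the E,E-olefins, ester axial at C4, the auxiliary shielding one face in the first closure), and divalent copper oxidises the tertiary C8 radical to the exocyclic 8(17)-olefin.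

Step 9
Reactants: 14 (1S,2R,5S)-8-phenylmenthyl 13-(tert-butyldimethylsilyloxy)-16,16-dimethoxy-3-oxo-14,15-dinor-ent-labd-8(17)-en-19-oate
Product: 15 13-(tert-butyldimethylsilyloxy)-16,16-dimethoxy-14,15-dinor-ent-labd-8(17)-ene-3α,19-diol
Conditions: LiAlH4, THF, 0 °C → reflux; aqueous NaOH work-up
Reagents that add atoms: none
Why: LiAlH4 reduces the C3 ketone by axial hydride delivery on the β-face (equatorial 3α-alcohol) and cleaves the hindered axial ester reductively to the C19 carbinol, releasing the auxiliary for recovery.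

Step 10
Reactants: 15 13-(tert-butyldimethylsilyloxy)-16,16-dimethoxy-14,15-dinor-ent-labd-8(17)-ene-3α,19-diol
Product: 16 3α,19-cyclic thionocarbonate of 15
Conditions: 1,1'-thiocarbonyldiimidazole, DMAP (cat.), toluene, 80 °C
Reagents that add atoms: 1,1'-thiocarbonyldiimidazole, S=C(n1ccnc1)n1ccnc1
Why: The equatorial 3α-hydroxyl and the axial C19 hydroxymethyl are gauche and close a six-membered cyclic thionocarbonate, a temporary ring that differentiates the two oxygens.

Step 11
Reactants: 16 3α,19-cyclic thionocarbonate of 15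
Product: 18 13-(tert-butyldimethylsilyloxy)-16,16-dimethoxy-14,15-dinor-ent-labd-8(17)-en-19-ol, via S-stannyl thiolcarbonate 17 (not isolated)
Conditions: Bu3SnH, AIBN (cat.), toluene, 110 °C; then K2CO3, MeOH/H2O, rt
Reagents that add atoms: none
Why: In this Barton-type radical deoxygenation of a cyclic thionocarbonate the stannyl radical adds to sulfur and β-scission goes toward the secondary C3 radical, not the primary C19 one, so C3 becomes CH2 while the C19 oxygen stays as a thiolcarbonate that is hydrolysed in the work-up.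

Step 12
Reactants: 18 13-(tert-butyldimethylsilyloxy)-16,16-dimethoxy-14,15-dinor-ent-labd-8(17)-en-19-ol
Product: 19 19-acetoxy-13-(tert-butyldimethylsilyloxy)-16,16-dimethoxy-14,15-dinor-ent-labd-8(17)-ene
Conditions: Ac2O, pyridine, DMAP (cat.), CH2Cl2, rt
Reagents that add atoms: acetic anhydride, CC(=O)OC(C)=O
Why: Acyl-transfer-catalysed acetylation of the primary neopentyl alcohol installs the C19 acetate of the target.

Step 13
Reactants: 19 19-acetoxy-13-(tert-butyldimethylsilyloxy)-16,16-dimethoxy-14,15-dinor-ent-labd-8(17)-ene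
Product: 20 19-acetoxy-16,16-dimethoxy-14,15-dinor-ent-labd-8(17)-en-13-ol
Conditions: Bu4NF, AcOH, THF, rt
Reagents that add atoms: none
Why: Fluoride desilylation buffered with acetic acid frees the C13 alcohol without touching the acetate or the acetal.

Step 14
Reactants: 20 19-acetoxy-16,16-dimethoxy-14,15-dinor-ent-labd-8(17)-en-13-ol
Product: 21 19-acetoxy-16,16-dimethoxy-14,15-dinor-ent-labd-8(17)-en-13-one
Conditions: Dess–Martin periodinane, NaHCO3, CH2Cl2, rt
Reagents that add atoms: none
Why: Dess–Martin oxidation gives the α-keto acetal under non-acidic conditions and removes the uncontrolled C13 centre.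

Step 15
Reactants: 21 19-acetoxy-16,16-dimethoxy-14,15-dinor-ent-labd-8(17)-en-13-one
Product: 25 19-acetoxy-16-methoxy-15,16-epoxy-ent-labda-8(17),13-diene, via lithium alkoxide adduct 22 (not isolated), via diazoalkene 23 (not isolated), via alkylidene carbene 24 (not isolated)
Conditions: Me3SiCHN2, n-BuLi, THF, −78 °C; then 21, −78 → 0 °C
Reagents that add atoms: trimethylsilyldiazomethane, C[Si](C)(C)C=[N+]=[N-]
Why: Proposed new method: lithio(trimethylsilyl)diazomethane adds to the C13 ketone, Peterson-type loss of lithium trimethylsilanolate gives the diazoalkene, and loss of N2 leaves the C14 alkylidene carbene, which inserts in a concerted way into a C–H bond of an acetal methoxy group lying 1,5 to it through C13–C16–O. The closest known reaction type is the formation of 2,5-dihydrofurans from α-alkoxy ketones and the same reagent by 1,5 C–H insertion next to ether oxygen; new here is insertion into a primary methoxy C–H of an α-keto dimethyl acetal. The five-membered ring O–C16–C13=C14–C15 closes by formal 1,5-insertion through a six-centre transition state, leaving the C13=C14 double bond where the butenolide needs it and the former methyl as the ring CH2. The only new stereocentre is the acetal carbon C16, which is not controlled and is erased in step 16. The step needs site selectivity against the tertiary C9–H bond and the 8(17)-olefin on the other branch; it is expected from lone-pair activation of six equivalent O–CH3 hydrogens, whereas insertion at C9 would build a spiro quaternary carbon next to quaternary C10. A 1,2-shift to the alkyne should be slow because both carbene substituents are sp3 carbons.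

Step 16
Reactants: 25 19-acetoxy-16-methoxy-15,16-epoxy-ent-labda-8(17),13-diene
Product: 27 19-acetoxy-ent-labda-8(17),13-dien-16,15-olide (the target), via lactol 26 (not isolated)
Conditions: CrO3, H2SO4, H2O, acetone, 0 °C
Reagents that add atoms: water, O
Why: In this Jones oxidation of a cyclic methyl acetal, acid-catalysed exchange with water gives the lactol and hexavalent chromium oxidises it to the lactone, so the acetal carbon fixes the carbonyl at C16, next to the substituted olefin carbon.

**Compound list**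

1 | 1,1-dimethoxypropan-2-one | CC(=O)C(OC)OC | starting material
2 | geranyl bromide | CC(C)=CCC/C(C)=C/CBr | starting material
3 | lithium enolate of 1 | C=C(O[Li])C(OC)OC | intermediate (not isolated)
4 | (E)-1,1-dimethoxy-6,10-dimethylundeca-5,9-dien-2-one | COC(OC)C(=O)CC/C=C(\C)CCC=C(C)C | intermediate
5 | (E)-1,1-dimethoxy-6,10-dimethylundeca-5,9-dien-2-ol | COC(OC)C(O)CC/C=C(\C)CCC=C(C)C | intermediate
6 | tert-butyldimethylsilyl ether of 5 | COC(OC)C(CC/C=C(\C)CCC=C(C)C)O[Si](C)(C)C(C)(C)C | intermediate
7 | (2E,6E)-10-(tert-butyldimethylsilyloxy)-11,11-dimethoxy-2,6-dimethylundeca-2,6-dien-1-ol | COC(OC)C(CC/C=C(\C)CC/C=C(\C)CO)O[Si](C)(C)C(C)(C)C | intermediate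
8 | (2E,6E)-1-bromo-10-(tert-butyldimethylsilyloxy)-11,11-dimethoxy-2,6-dimethylundeca-2,6-diene | COC(OC)C(CC/C=C(\C)CC/C=C(\C)CBr)O[Si](C)(C)C(C)(C)C | intermediate
9 | ethyl 2-methyl-3-oxobutanoate | CCOC(=O)C(C)C(C)=O | starting material
10 | (1S,2R,5S)-5-methyl-2-(2-phenylpropan-2-yl)cyclohexan-1-ol, (+)-8-phenylmenthol | O[C@H]1C[C@@H](C)CC[C@@H]1C(C)(C)c1ccccc1 | starting material
11 | (1S,2R,5S)-8-phenylmenthyl 2-methyl-3-oxobutanoate | CC(=O)C(C)C(=O)O[C@H]1C[C@@H](C)CC[C@@H]1C(C)(C)c1ccccc1 | intermediate
12 | dilithium dianion (bis-enolate) of 11 | C=C(O[Li])C(C)=C(O[Li])O[C@H]1C[C@@H](C)CC[C@@H]1C(C)(C)c1ccccc1 | intermediate (not isolated)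
13 | (1S,2R,5S)-8-phenylmenthyl (6E,10E)-14-(tert-butyldimethylsilyloxy)-15,15-dimethoxy-2,6,10-trimethyl-3-oxopentadeca-6,10-dienoate | COC(OC)C(CC/C=C(\C)CC/C=C(\C)CCC(=O)C(C)C(=O)O[C@H]1C[C@@H](C)CC[C@@H]1C(C)(C)c1ccccc1)O[Si](C)(C)C(C)(C)C | intermediate
14 | bicyclic keto ester: 3-oxo, 4α-CO2(8-phenylmenthyl) axial, 4β-Me, 10α-Me, 5β-H, 9β-H, 8(17)-methylene, 9α-CH2CH2CH(OTBS)CH(OMe)2 | C=C1CC[C@@H]2[C@](C)(C(=O)O[C@H]3C[C@@H](C)CC[C@@H]3C(C)(C)c3ccccc3)C(=O)CC[C@@]2(C)[C@@H]1CCC(O[Si](C)(C)C(C)(C)C)C(OC)OC | intermediate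
15 | 3α,19-diol (3α-OH equatorial, 19-CH2OH axial) | C=C1CC[C@@H]2[C@](C)(CO)[C@H](O)CC[C@@]2(C)[C@@H]1CCC(O[Si](C)(C)C(C)(C)C)C(OC)OC | intermediate
16 | 3α,19-cyclic thionocarbonate of 15 | C=C1CC[C@@H]2[C@]3(C)COC(=S)O[C@@H]3CC[C@@]2(C)[C@@H]1CCC(O[Si](C)(C)C(C)(C)C)C(OC)OC | intermediate
17 | 3-deoxy 19-O-[(tributylstannylthio)carbonyl] derivative | C=C1CC[C@@H]2[C@](C)(COC(=O)S[Sn](CCCC)(CCCC)CCCC)CCC[C@@]2(C)[C@@H]1CCC(O[Si](C)(C)C(C)(C)C)C(OC)OC | intermediate (not isolated)
18 | 13-(tert-butyldimethylsilyloxy)-16,16-dimethoxy-14,15-dinor-ent-labd-8(17)-en-19-ol | C=C1CC[C@@H]2[C@](C)(CO)CCC[C@@]2(C)[C@@H]1CCC(O[Si](C)(C)C(C)(C)C)C(OC)OC | intermediate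
19 | 19-acetate of 18 | C=C1CC[C@@H]2[C@](C)(COC(C)=O)CCC[C@@]2(C)[C@@H]1CCC(O[Si](C)(C)C(C)(C)C)C(OC)OC | intermediate
20 | 19-acetoxy-16,16-dimethoxy-14,15-dinor-ent-labd-8(17)-en-13-ol | C=C1CC[C@@H]2[C@](C)(COC(C)=O)CCC[C@@]2(C)[C@@H]1CCC(O)C(OC)OC | intermediate
21 | 19-acetoxy-16,16-dimethoxy-14,15-dinor-ent-labd-8(17)-en-13-one | C=C1CC[C@@H]2[C@](C)(COC(C)=O)CCC[C@@]2(C)[C@@H]1CCC(=O)C(OC)OC | intermediate
22 | lithium alkoxide adduct of 21 with lithio(trimethylsilyl)diazomethane | C=C1CC[C@@H]2[C@](C)(COC(C)=O)CCC[C@@]2(C)[C@@H]1CCC(O[Li])(C(OC)OC)C(=[N+]=[N-])[Si](C)(C)C | intermediate (not isolated)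
23 | C14 diazoalkene | C=C1CC[C@@H]2[C@](C)(COC(C)=O)CCC[C@@]2(C)[C@@H]1CCC(=C=[N+]=[N-])C(OC)OC | intermediate (not isolated)
24 | C14 alkylidene carbene | C=C1CC[C@@H]2[C@](C)(COC(C)=O)CCC[C@@]2(C)[C@@H]1CCC(=[C])C(OC)OC | intermediate (not isolated)
25 | 19-acetoxy-16-methoxy-15,16-epoxy-ent-labda-8(17),13-diene (3-substituted 2-methoxy-2,5-dihydrofuran) | C=C1CC[C@@H]2[C@](C)(COC(C)=O)CCC[C@@]2(C)[C@@H]1CCC1=CCOC1OC | intermediate
26 | 19-acetoxy-15,16-epoxy-ent-labda-8(17),13-dien-16-ol (lactol) | C=C1CC[C@@H]2[C@](C)(COC(C)=O)CCC[C@@]2(C)[C@@H]1CCC1=CCOC1O | intermediate (not isolated)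
27 | [(1R,4aS,5R,8aS)-1,4a-dimethyl-6-methylidene-5-[2-(2-oxo-2,5-dihydrofuran-3-yl)ethyl]decahydronaphthalen-1-yl]methyl acetate | C=C1CC[C@@H]2[C@](C)(COC(C)=O)CCC[C@@]2(C)[C@@H]1CCC1=CCOC1=O | target

**Step count and risks**

Total steps: 16. Longest linear sequence: 15 (steps 1–5 and 7–16); step 6 is a one-step branch.

Steps most likely to fail:

1. Step 15 (proposed new method). The carbene may lose site selectivity, inserting into the tertiary C9–H bond or adding to the 8(17)-olefin instead of the methoxy C–H. The fallback closes the same ring from its other end by known chemistry, setting out from 21. Wittig methylenation (Ph3P=CH2, THF, 0 °C) gives the C13 methylene acetal F1. Mild hydrolysis (oxalic acid on wet silica, CH2Cl2) gives the 2-substituted acrolein F2. Pinnick oxidation (NaClO2, NaH2PO4, 2-methyl-2-butene, t-BuOH/H2O) gives the acrylic acid F3. Allyl bromide with K2CO3 in DMF gives the allyl ester F4. Ring-closing metathesis (second-generation Grubbs catalyst, toluene, 80 °C) then forms C13=C14 with loss of ethene, and the route is rejoined at 27.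

2. Step 8. Facial selectivity of the first ring closure under auxiliary control may be poor, or its sense may be opposite to the one assumed. The fallback sets the absolute configuration by resolution, setting out from bromide 8 and ethyl ester 9. Dianion alkylation as in step 7 gives the ethyl ester polyene F5. Cyclisation as in step 8 gives the racemic keto ester F6. LiAlH4 gives the racemic diol, that is 15 together with its decalin antipode F7. A lipase (serine hydrolase class, for example Burkholderia cepacia lipase, vinyl acetate, tert-butyl methyl ether) acetylates one antipode. The antipode of the required series is taken on as 15, either directly if it is the unreacted one, or after K2CO3/MeOH methanolysis of its 19-acetate F8 if it is the acylated one. The route is rejoined at 15.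

3. Step 16. Acid-promoted loss of methanol may aromatise the dihydrofuran to the 3-substituted furan, or the open hydroxy-enal form may be over-oxidised. The fallback oxidises before it hydrolyses, setting out from 25. DDQ (CH2Cl2, rt) dehydrogenates the ring to the 2-methoxyfuran F9 by hydride abstraction at the acetal carbon and proton loss from C15. Brief dilute aqueous HCl in THF then hydrolyses this 2-alkoxyfuran (protonation at C15, water at C16, loss of methanol) to the conjugated butenolide, and the route is rejoined at 27.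

**Further compounds**

F1 | step 15 | 19-acetoxy-13-methylene-16,16-dimethoxy acetal (C13=CH2 in place of the ketone of 21) | C=C1CC[C@@H]2[C@](C)(COC(C)=O)CCC[C@@]2(C)[C@@H]1CCC(=C)C(OC)OC
F2 | step 15 | 2-substituted acrolein (C16 aldehyde, C13=CH2) | C=C1CC[C@@H]2[C@](C)(COC(C)=O)CCC[C@@]2(C)[C@@H]1CCC(=C)C=O
F3 | step 15 | 2-substituted acrylic acid (C16 acid, C13=CH2) | C=C1CC[C@@H]2[C@](C)(COC(C)=O)CCC[C@@]2(C)[C@@H]1CCC(=C)C(=O)O
F4 | step 15 | allyl ester of F3 | C=C1CC[C@@H]2[C@](C)(COC(C)=O)CCC[C@@]2(C)[C@@H]1CCC(=C)C(=O)OCC=C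
F5 | step 8 | ethyl (6E,10E)-14-(tert-butyldimethylsilyloxy)-15,15-dimethoxy-2,6,10-trimethyl-3-oxopentadeca-6,10-dienoate | COC(OC)C(CC/C=C(\C)CC/C=C(\C)CCC(=O)C(C)C(=O)OCC)O[Si](C)(C)C(C)(C)C
F6 | step 8 | racemic bicyclic ethyl keto ester (ethyl ester analogue of 14; enantiomer of the required series drawn) | C=C1CC[C@@H]2[C@](C)(C(=O)OCC)C(=O)CC[C@@]2(C)[C@@H]1CCC(O[Si](C)(C)C(C)(C)C)C(OC)OC
F7 | step 8 | decalin antipode of 15 (present with 15 in the racemic diol) | C=C1CC[C@H]2[C@@](C)(CO)[C@@H](O)CC[C@]2(C)[C@H]1CCC(O[Si](C)(C)C(C)(C)C)C(OC)OC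
F8 | step 8 | 19-acetate of 15 | C=C1CC[C@@H]2[C@](C)(COC(C)=O)[C@H](O)CC[C@@]2(C)[C@@H]1CCC(O[Si](C)(C)C(C)(C)C)C(OC)OC
F9 | step 16 | 19-acetoxy-16-methoxy-15,16-epoxy-ent-labda-8(17),13(16),14-triene (3-substituted 2-methoxyfuran) | C=C1CC[C@@H]2[C@](C)(COC(C)=O)CCC[C@@]2(C)[C@@H]1CCc1ccoc1OC
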